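## Retrosynthetic overview

- Target 14 is the tridepside ring A–O–CO–ring B–O–CO–ring C (methyl gyrophorate). Esterification of benzyl-protected orsellinic acids followed by hydrogenolysis is set aside, and no protecting groups are used.
- Each depside C(=O)–OAr bond comes from capture of a ketene by a free phenol. B–A bond: 14 ⇒ quinoketene 13 (photolysis of benzodioxinone 11) + methyl orsellinate 12.
- C–B bond and ring C: 11 ⇒ aryl 3,5,7-trioxooctanoate 9 (aldol aromatization) ⇒ acylketene 8 (thermolysis of 5) + phenol 7.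
- Ring B: 7 ⇐ diketo-dioxinone 5 by aldol aromatization with the dioxinone kept; 5 ⇐ keto-dioxinone 3 + acetyl Weinreb amide ⇐ dioxinone 1 + AcCl.
- Ring order: ring B is formed in step 3, ring C in step 4; ring A is purchased (12) and joined last in step 5.

Assumption: the target has no stereocentre or other stereogenic element, so it is achiral and "single enantiomer" needs no stereocontrol; 1 and 12 are taken as purchased.

## Route

Step 1
Reactants: 1 2,2,6-trimethyl-4H-1,3-dioxin-4-one
Product: 3 2,2-dimethyl-6-(2-oxopropyl)-4H-1,3-dioxin-4-one, via lithium dienolate 2 (not isolated)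
Conditions: 1 (2.0 equiv), LiN(SiMe3)2 (2.0 equiv), THF, −78 °C, 1 h; AcCl (1.0 equiv), −78 → −20 °C; aq HCl quench
Reagents that add atoms: acetyl chloride, CC(=O)Cl
Why: γ-deprotonation gives the vinylogous lithium dienolate, which is C-acylated at its exocyclic carbon by AcCl (crossed Claisen-type acylation); the second equivalent of dienolate acts as base for the more acidic β-keto product, so double acylation is suppressed and 1 is recovered.

Step 2
Reactants: 3 2,2-dimethyl-6-(2-oxopropyl)-4H-1,3-dioxin-4-one
Product: 5 2,2-dimethyl-6-(2,4-dioxopentyl)-4H-1,3-dioxin-4-one, via dilithium dianion 4 (not isolated)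
Conditions: LiN(iPr)2 (2.2 equiv), THF, −78 °C, 45 min; MeC(O)N(OMe)Me (1.1 equiv), −78 → −40 °C; aq HCl quench to pH 3; rapid chromatography, store cold
Reagents that add atoms: N-methoxy-N-methylacetamide, CC(=O)N(C)OC
Why: double deprotonation places the more reactive carbanion on the terminal methyl, which attacks the Weinreb amide (crossed Claisen condensation of a 1,3-dicarbonyl dianion), and the Weinreb amide limits the reaction to mono-acylation.

Step 3
Reactants: 5 2,2-dimethyl-6-(2,4-dioxopentyl)-4H-1,3-dioxin-4-one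
Product: 7 orsellinic acid acetonide (7-hydroxy-2,2,5-trimethyl-4H-1,3-benzodioxin-4-one), via bicyclic aldol carbinol 6 (not isolated)
Conditions: Et3N (1.0 equiv), CH2Cl2, 0 → 23 °C, 12 h; 1 M HCl wash
Reagents that add atoms: none
Why: the amine forms the extended dienolate of the diketo-dioxinone, whose dioxinone C5 adds to the terminal methyl ketone (intramolecular vinylogous aldol addition); dehydration and enolization then give the resorcylate ring B with the dioxinone intact (known aldol aromatization of diketo-dioxinones), and the two stereocentres of 6 are lost on aromatization.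

Step 4
Reactants: 5 2,2-dimethyl-6-(2,4-dioxopentyl)-4H-1,3-dioxin-4-one; 7 orsellinic acid acetonide (7-hydroxy-2,2,5-trimethyl-4H-1,3-benzodioxin-4-one)
Product: 11 2,2,5-trimethyl-4-oxo-4H-1,3-benzodioxin-7-yl 2,4-dihydroxy-6-methylbenzoate, via acylketene 8 (not isolated), via triketo ester 9 (not isolated), via cyclohexanedione carbinol 10 (not isolated)
Conditions: 7 (2.0 equiv), PhMe, 110 °C, 5 added over 1 h by syringe pump, then 30 min; evaporate; Et3N (1.0 equiv), CH2Cl2, 0 → 23 °C, 6 h; 1 M HCl wash; excess 7 recovered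
Reagents that add atoms: none
Why: Proposed new method: retro-[4+2] loss of acetone from 5 gives acylketene 8, which is captured by the only phenol of 7 faster than it closes to a pyrone because 7 is in excess and 8 is kept dilute (the benzodioxinone of 7 does not open at 110 °C), and aryl 3,5,7-trioxooctanoate 9 then closes by amine-promoted C2-to-C7 intramolecular aldol addition and dehydration to ring C; the closest known reaction type is dioxinone thermolysis, alcohol trapping and biomimetic aldol aromatization to alkyl resorcylates, extended here to a phenol nucleophile and a non-nucleophilic base so that the aryl ester is kept.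

Step 5
Reactants: 11 2,2,5-trimethyl-4-oxo-4H-1,3-benzodioxin-7-yl 2,4-dihydroxy-6-methylbenzoate; 12 methyl orsellinate (methyl 2,4-dihydroxy-6-methylbenzoate)
Product: 14 methyl gyrophorate (target CNP0212402.0), via quinoketene 13 (not isolated)
Conditions: 11 (5 mM), 12 (4.0 equiv), hν 300 nm, degassed CH2Cl2, quartz, 23 °C, stopped at about 70% conversion; chromatography; 11 and excess 12 recovered
Reagents that add atoms: none
Why: excitation of the benzodioxinone triggers photochemical retro-[4+2] loss of acetone to quinoketene 13 (photochemical acylation with salicylate acetonides), which under neutral conditions is captured by the 4-OH of 12, its only phenol not hydrogen-bonded to an ester carbonyl; 12 is in excess so that it outcompetes the ring C 4-OH, and capture restores aromatic ring B with its 2-OH.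

## Compound list

1 | 2,2,6-trimethyl-4H-1,3-dioxin-4-one | CC1=CC(=O)OC(C)(C)O1 | starting material
2 | lithium 2,2-dimethyl-6-methylidene-6H-1,3-dioxin-4-olate (lithium dienolate of 1, not isolated) | [Li+].[O-]C1=CC(=C)OC(C)(C)O1 | intermediate
3 | 2,2-dimethyl-6-(2-oxopropyl)-4H-1,3-dioxin-4-one (keto-dioxinone) | CC(=O)CC1=CC(=O)OC(C)(C)O1 | intermediate
4 | dilithium dianion of 3, drawn as the bis-enolate (not isolated) | [Li+].[Li+].C=C([O-])C=C1C=C([O-])OC(C)(C)O1 | intermediate
5 | 2,2-dimethyl-6-(2,4-dioxopentyl)-4H-1,3-dioxin-4-one (diketo-dioxinone, keto tautomer drawn) | CC(=O)CC(=O)CC1=CC(=O)OC(C)(C)O1 | intermediate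
6 | 5-hydroxy-2,2,5-trimethyl-4a,5,6,7-tetrahydro-4H-1,3-benzodioxine-4,7-dione (racemic diastereomer mixture, both stereocentres lost on aromatization, not isolated) | CC1(O)CC(=O)C=C2OC(C)(C)OC(=O)C21 | intermediate
7 | orsellinic acid acetonide, 7-hydroxy-2,2,5-trimethyl-4H-1,3-benzodioxin-4-one | Cc1cc(O)cc2OC(C)(C)OC(=O)c12 | intermediate
8 | oct-1-ene-1,3,5,7-tetrone (acylketene, not isolated) | CC(=O)CC(=O)CC(=O)C=C=O | intermediate
9 | 2,2,5-trimethyl-4-oxo-4H-1,3-benzodioxin-7-yl 3,5,7-trioxooctanoate (keto tautomer drawn, not isolated) | Cc1cc(OC(=O)CC(=O)CC(=O)CC(C)=O)cc2OC(C)(C)OC(=O)c12 | intermediate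
10 | 2,2,5-trimethyl-4-oxo-4H-1,3-benzodioxin-7-yl 2-hydroxy-2-methyl-4,6-dioxocyclohexane-1-carboxylate (racemic diastereomer mixture, both stereocentres lost on dehydration, not isolated) | Cc1cc(OC(=O)C3C(=O)CC(=O)CC3(C)O)cc2OC(C)(C)OC(=O)c12 | intermediate
11 | 2,2,5-trimethyl-4-oxo-4H-1,3-benzodioxin-7-yl 2,4-dihydroxy-6-methylbenzoate (ring C ester of ring B acetonide) | Cc1cc(OC(=O)c3c(C)cc(O)cc3O)cc2OC(C)(C)OC(=O)c12 | intermediate
12 | methyl orsellinate, methyl 2,4-dihydroxy-6-methylbenzoate | COC(=O)c1c(C)cc(O)cc1O | starting material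
13 | 5-methyl-4-(oxomethylidene)-3-oxocyclohexa-1,5-dien-1-yl 2,4-dihydroxy-6-methylbenzoate (quinoketene, not isolated) | O=C=C1C(C)=CC(OC(=O)c2c(C)cc(O)cc2O)=CC1=O | intermediate
14 | methyl gyrophorate, methyl 4-({4-[(2,4-dihydroxy-6-methylbenzoyl)oxy]-2-hydroxy-6-methylbenzoyl}oxy)-2-hydroxy-6-methylbenzoate (achiral) | COC(=O)c1c(C)cc(OC(=O)c2c(C)cc(OC(=O)c3c(C)cc(O)cc3O)cc2O)cc1O | target

## Step count and risks

Total step count: 5. Longest linear sequence: 5 steps (1 → 3 → 5 → 7 → 11 → 14); building block 5 enters twice, in step 3 and in step 4.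

Most likely to fail, first: the photochemical capture that makes 14 from 11 and 12. The depside ester of 11 and of the product can undergo photo-Fries rearrangement. The excess of 12 absorbs part of the light. The free ring C 4-OH of 11 and 14 can also trap the quinoketene and give oligomers. The fallback sets out from 5 and 12 and comes back at 14; it uses no light and builds rings B and C one after the other on ring A. Slow addition of 5 to 12 (2 equiv) in PhMe at 110 °C acylates the 4-OH of 12 through acylketene 8 and gives the triketo ester 3-hydroxy-4-(methoxycarbonyl)-5-methylphenyl 3,5,7-trioxooctanoate F1. Et3N in CH2Cl2 closes it by C2-to-C7 aldol addition to the carbinol 3-hydroxy-4-(methoxycarbonyl)-5-methylphenyl 2-hydroxy-2-methyl-4,6-dioxocyclohexane-1-carboxylate F2, which dehydrates to methyl lecanorate, methyl 4-[(2,4-dihydroxy-6-methylbenzoyl)oxy]-2-hydroxy-6-methylbenzoate F3. A second thermolysis of 5 in the presence of F3 (PhMe/1,4-dioxane 3:1, 105 °C) acylates the ring B 4-OH, the only phenol of F3 not hydrogen-bonded to an ortho ester carbonyl. This gives the triketo ester methyl 2-hydroxy-4-({2-hydroxy-6-methyl-4-[(3,5,7-trioxooctanoyl)oxy]benzoyl}oxy)-6-methylbenzoate F4. Et3N in CH2Cl2 cyclizes F4 to the carbinol methyl 2-hydroxy-4-[(2-hydroxy-4-{[(2-hydroxy-2-methyl-4,6-dioxocyclohexyl)carbonyl]oxy}-6-methylbenzoyl)oxy]-6-methylbenzoate F5, whose dehydration delivers 14.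

Second: the acylketene capture and aldol aromatization that makes 11 from 5 and 7. A phenol is a weaker ketene trap than the alcohols normally used. The aryl ester of 9 is also a good leaving group, so loss of 7 by lactonization to a 4-hydroxy-2-pyrone or by C6-to-C1 Claisen closure can compete with the wanted aldol. The fallback sets out from 7 and comes back at 11; it joins two preformed aromatic rings by classical esterification with one benzyl ether. BnBr and K2CO3 in acetone convert part of 7 into 7-(benzyloxy)-2,2,5-trimethyl-4H-1,3-benzodioxin-4-one F6. KOH in aqueous DMSO followed by cold acidification opens the acetonide to 4-(benzyloxy)-2-hydroxy-6-methylbenzoic acid F7. Carbodiimide coupling of F7 with the phenol of 7 (N,N'-dicyclohexylcarbodiimide, PhMe, 23 °C) gives 2,2,5-trimethyl-4-oxo-4H-1,3-benzodioxin-7-yl 4-(benzyloxy)-2-hydroxy-6-methylbenzoate F8. H2 over Pd/C in EtOAc removes the benzyl group and gives 11.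

Third: the dianion acylation that makes 5 from 3. Proton transfer between dianion 4 and the product, and premature self-aromatization of 5 on silica or under base, can erode the yield. The fallback sets out from 3 and comes back at 5; it replaces the Claisen acylation by an aldol addition and oxidation. Dianion 4 (LiN(iPr)2, THF, −78 °C) adds to acetaldehyde to give the racemic aldol 6-(4-hydroxy-2-oxopentyl)-2,2-dimethyl-4H-1,3-dioxin-4-one F9. Dess–Martin periodinane (CH2Cl2, 0 °C) oxidizes the secondary alcohol to the 1,3-diketone 5, which removes the stereocentre.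

## Further compounds

F1 | step 5 | 3-hydroxy-4-(methoxycarbonyl)-5-methylphenyl 3,5,7-trioxooctanoate | COC(=O)c1c(C)cc(OC(=O)CC(=O)CC(=O)CC(C)=O)cc1O
F2 | step 5 | 3-hydroxy-4-(methoxycarbonyl)-5-methylphenyl 2-hydroxy-2-methyl-4,6-dioxocyclohexane-1-carboxylate (racemic diastereomer mixture) | COC(=O)c1c(C)cc(OC(=O)C2C(=O)CC(=O)CC2(C)O)cc1O
F3 | step 5 | methyl lecanorate, methyl 4-[(2,4-dihydroxy-6-methylbenzoyl)oxy]-2-hydroxy-6-methylbenzoate | COC(=O)c1c(C)cc(OC(=O)c2c(C)cc(O)cc2O)cc1O
F4 | step 5 | methyl 2-hydroxy-4-({2-hydroxy-6-methyl-4-[(3,5,7-trioxooctanoyl)oxy]benzoyl}oxy)-6-methylbenzoate | COC(=O)c1c(C)cc(OC(=O)c2c(C)cc(OC(=O)CC(=O)CC(=O)CC(C)=O)cc2O)cc1O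
F5 | step 5 | methyl 2-hydroxy-4-[(2-hydroxy-4-{[(2-hydroxy-2-methyl-4,6-dioxocyclohexyl)carbonyl]oxy}-6-methylbenzoyl)oxy]-6-methylbenzoate (racemic diastereomer mixture) | COC(=O)c1c(C)cc(OC(=O)c2c(C)cc(OC(=O)C3C(=O)CC(=O)CC3(C)O)cc2O)cc1O
F6 | step 4 | 7-(benzyloxy)-2,2,5-trimethyl-4H-1,3-benzodioxin-4-one | Cc1cc(OCc3ccccc3)cc2OC(C)(C)OC(=O)c12
F7 | step 4 | 4-(benzyloxy)-2-hydroxy-6-methylbenzoic acid | Cc1cc(OCc2ccccc2)cc(O)c1C(=O)O
F8 | step 4 | 2,2,5-trimethyl-4-oxo-4H-1,3-benzodioxin-7-yl 4-(benzyloxy)-2-hydroxy-6-methylbenzoate | Cc1cc(OC(=O)c3c(C)cc(OCc4ccccc4)cc3O)cc2OC(C)(C)OC(=O)c12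
F9 | step 2 | 6-(4-hydroxy-2-oxopentyl)-2,2-dimethyl-4H-1,3-dioxin-4-one (racemic) | CC(O)CC(=O)CC1=CC(=O)OC(C)(C)O1
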